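## Retrosynthetic overview

1. C7–H ⇐ C7–OMe: the target comes from reductive removal of a second ring methoxy group, carried only to keep the precursor dienone symmetric.
2. O1–C7a and C2–H ⇐ one desymmetrising reductive oxa-Michael cyclisation of an aryl ketone onto a 4,4-disubstituted 2,6-dimethoxycyclohexa-2,5-dienone; this closes the tetrahydrofuran ring and sets C2, C3, C3a and C7a.
3. C3a–allyl ⇐ dearomative para-allylation of a 4-alkyl-2,6-dimethoxyphenol; the six-membered carbocycle is the former arene.
4. C3–aryl ⇐ Pd-catalysed α-arylation of 3',4'-dimethoxypropiophenone with 4-bromo-2,6-dimethoxyphenol.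
5. Ring order: carbocycle first (by dearomatisation), tetrahydrofuran ring last (by C–O bond formation).

Locants are those of the benzofuranone: O1, C2 (aryl), C3 (methyl), C3a (allyl), C4=C5(OMe), C6 (C=O), C7, C7a.

The enantiomer of the acid that gives the (3aR,7aR) series shown is used in step 3.

## Route

Step 1
Reactants: 1 1-(3,4-dimethoxyphenyl)propan-1-one; 2 4-bromo-2,6-dimethoxyphenol
Product: 3 rac-1-(3,4-dimethoxyphenyl)-2-(4-hydroxy-3,5-dimethoxyphenyl)propan-1-one
Conditions: Pd(OAc)2 (2 mol%), XPhos (4 mol%), NaOt-Bu (2.4 equiv), toluene, 80 °C; aq. NH4Cl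
Reagents that add atoms: none
Why: Palladium-catalysed ketone α-arylation (Buchwald–Hartwig type) of deprotonated 1 with the aryl bromide, whose phenol is deprotonated in the flask to a hindered phenoxide that does not O-arylate, while the product stays deprotonated and so is not arylated twice; the new stereocentre is formed racemic on purpose because it is re-set in step 3.

Step 2
Reactants: 3 rac-1-(3,4-dimethoxyphenyl)-2-(4-hydroxy-3,5-dimethoxyphenyl)propan-1-one
Product: 4 rac-4-[1-(3,4-dimethoxyphenyl)-1-oxopropan-2-yl]-2,6-dimethoxy-4-(prop-2-en-1-yl)cyclohexa-2,5-dien-1-one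
Conditions: Pd(PPh3)4 (5 mol%), allyl methyl carbonate (1.05 equiv), toluene, 50 °C
Reagents that add atoms: allyl methyl carbonate, C=CCOC(=O)OC
Why: Dearomative Tsuji–Trost allylation in which the methoxide released from the carbonate deprotonates the phenol, O-allylation is reversible under zerovalent palladium and C-allylation at the para carbon is not, so the mixture funnels to the cross-conjugated 4,4-disubstituted dienone (an ortho adduct would reach the same product by Cope rearrangement); the new quaternary carbon carries two identical methoxy-enone arms and is therefore not a stereocentre, and the α-carbon stays racemic.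

Step 3
Reactants: 4 rac-4-[1-(3,4-dimethoxyphenyl)-1-oxopropan-2-yl]-2,6-dimethoxy-4-(prop-2-en-1-yl)cyclohexa-2,5-dien-1-one
Product: 7 (2S,3R,3aR,7aR)-2-(3,4-dimethoxyphenyl)-5,7-dimethoxy-3-methyl-3a-(prop-2-en-1-yl)-3,3a,7,7a-tetrahydro-1-benzofuran-6(2H)-one (both C7 epimers), via oxocarbenium ion 5 (not isolated), via dienol 6 (not isolated)
Conditions: TRIP N-triflylphosphoramide [3,3'-bis(2,4,6-triisopropylphenyl)-1,1'-binaphthyl-2,2'-diyl N-(trifluoromethylsulfonyl)phosphoramide] (10 mol%, its enantiomer chosen for the drawn configuration), Hantzsch ester (1.3 equiv), toluene, 5 Å MS, 40 °C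
Reagents that add atoms: none
Why: Proposed new method: a chiral-Brønsted-acid-catalysed desymmetrising reductive oxa-Michael cyclisation in which a ketone oxygen, not a hydroxyl group, is the nucleophile; the acid activates the dienone carbonyl, the aryl ketone oxygen adds 5-exo to one of the two methoxy-enone β-carbons from the face that carries the side chain (O1–C7a bond, cis ring fusion), the resulting 3,4-dimethoxyphenyl-stabilised oxocarbenium ion 5 is held as an ion pair with the chiral phosphoramidate, and the Hantzsch ester, which reduces neither the free aryl ketone nor the hydrogen-bonded enones, transfers hydride to C2 from the convex face (the face of the allyl group and H-7a) and anti to the C3 methyl group, which places aryl and methyl cis as in the target, before the C6 enol 6 tautomerises to 7; because the cyclisation is reversible and the α-carbon of 4 epimerises by acid-catalysed enolisation, both enantiomers of 4 drain through the ion pair that is reduced fastest (dynamic kinetic asymmetric transformation), so that C3a and C7a are set by the catalyst and C2 and C3 by the bicyclic cation; the closest known reaction types are the chiral-phosphoric-acid-catalysed desymmetrising oxa-Michael addition of hydroxyalkyl-cyclohexadienones and the chiral-acid/Hantzsch-ester transfer hydrogenation of aryl-substituted cyclic oxocarbenium (pyrylium-type) ions.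

Step 4
Reactants: 7 (2S,3R,3aR,7aR)-2-(3,4-dimethoxyphenyl)-5,7-dimethoxy-3-methyl-3a-(prop-2-en-1-yl)-3,3a,7,7a-tetrahydro-1-benzofuran-6(2H)-one (both C7 epimers)
Product: 8 (2S,3R,3aR,7aS)-2-(3,4-dimethoxyphenyl)-5-methoxy-3-methyl-3a-(prop-2-en-1-yl)-3,3a,7,7a-tetrahydro-1-benzofuran-6(2H)-one
Conditions: SmI2 (2.2 equiv, added slowly), THF/MeOH (10:1), −78 °C; aq. NH4Cl
Reagents that add atoms: none
Why: Reductive cleavage of an α-alkoxy ketone by SmI2 (Molander-type α-deoxygenation), in which two single-electron transfers to the C6 ketone break the adjacent sp3 C7–OMe bond and methanol supplies the proton at C7, while the vinylic C5 methoxy group, the allyl group and the benzylic ether are inert; no stereocentre is touched (C7 ceases to be one, and C7a changes descriptor from R to S only because C7 loses its oxygen), and a retro-oxa-Michael opening, should it occur, can only re-close onto the same enone arm with the cis fusion fixed by C3a.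

## Compound list

1 | 1-(3,4-dimethoxyphenyl)propan-1-one (3',4'-dimethoxypropiophenone) | CCC(=O)c1ccc(OC)c(OC)c1 | starting material
2 | 4-bromo-2,6-dimethoxyphenol | COc1cc(Br)cc(OC)c1O | starting material
3 | rac-1-(3,4-dimethoxyphenyl)-2-(4-hydroxy-3,5-dimethoxyphenyl)propan-1-one | CC(C(=O)c1ccc(OC)c(OC)c1)c1cc(OC)c(O)c(OC)c1 | intermediate
4 | rac-4-[1-(3,4-dimethoxyphenyl)-1-oxopropan-2-yl]-2,6-dimethoxy-4-(prop-2-en-1-yl)cyclohexa-2,5-dien-1-one | CC(C(=O)c1ccc(OC)c(OC)c1)C1(CC=C)C=C(OC)C(=O)C(OC)=C1 | intermediate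
5 | oxocarbenium ion: cis-fused (3R,3aS,7aR) bicyclic cation with O1=C2 carrying the 3,4-dimethoxyphenyl group, 3-methyl, 3a-allyl, 5,7-dimethoxy and a C6 enol OH, paired with the chiral phosphoramidate | C=CC[C@@]12C=C(OC)C(O)=C(OC)[C@@H]1[O+]=C(c1ccc(OC)c(OC)c1)[C@@H]2C | intermediate (not isolated)
6 | (2S,3R,3aR,7aR)-2-(3,4-dimethoxyphenyl)-5,7-dimethoxy-3-methyl-3a-(prop-2-en-1-yl)-2,3,3a,7a-tetrahydro-1-benzofuran-6-ol (dienol) | C=CC[C@@]12C=C(OC)C(O)=C(OC)[C@@H]1O[C@H](c1ccc(OC)c(OC)c1)[C@@H]2C | intermediate (not isolated)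
7 | (2S,3R,3aR,7aR)-2-(3,4-dimethoxyphenyl)-5,7-dimethoxy-3-methyl-3a-(prop-2-en-1-yl)-3,3a,7,7a-tetrahydro-1-benzofuran-6(2H)-one, both C7 epimers | C=CC[C@@]12C=C(OC)C(=O)C(OC)[C@@H]1O[C@H](c1ccc(OC)c(OC)c1)[C@@H]2C | intermediate
8 | (2S,3R,3aR,7aS)-2-(3,4-dimethoxyphenyl)-5-methoxy-3-methyl-3a-(prop-2-en-1-yl)-3,3a,7,7a-tetrahydro-1-benzofuran-6(2H)-one | C=CC[C@@]12C=C(OC)C(=O)C[C@@H]1O[C@H](c1ccc(OC)c(OC)c1)[C@@H]2C | target

## Step count and risks

Total step count: 4. Longest linear sequence: 4 steps (from 1 or 2).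

The three steps most likely to fail, in this order, are step 3, step 2 and step 1.

**Step 3 (the proposed new step).** The ketone oxygen is a weak nucleophile, so cyclisation may be slow. The Hantzsch ester may instead reduce a dienone arm or open the product's benzylic ether. The chiral anion may not discriminate the ion pairs well. The fallback uses known chemistry, sets out from 3 and comes back at 7. Ketone 3 is hydrogenated with dynamic kinetic resolution (RuCl2[(S)-xylbinap][(S)-daipen], KOt-Bu 1.2 equiv, i-PrOH, H2) to the Felkin (threo) alcohol (1R,2R)-1-(3,4-dimethoxyphenyl)-2-(4-hydroxy-3,5-dimethoxyphenyl)propan-1-ol F4. Direct reduction gives the wrong carbinol epimer for the target, so the carbinol is inverted by a Mitsunobu reaction (4-nitrobenzoic acid, PPh3, DIAD) to (1S,2R)-1-(3,4-dimethoxyphenyl)-2-(4-hydroxy-3,5-dimethoxyphenyl)propyl 4-nitrobenzoate F5. Methanolysis (K2CO3, MeOH) gives the erythro alcohol (1S,2R)-1-(3,4-dimethoxyphenyl)-2-(4-hydroxy-3,5-dimethoxyphenyl)propan-1-ol F6. Dearomative allylation as in step 2 gives 4-[(1S,2R)-1-(3,4-dimethoxyphenyl)-1-hydroxypropan-2-yl]-2,6-dimethoxy-4-(prop-2-en-1-yl)cyclohexa-2,5-dien-1-one F7. A chiral-phosphoric-acid-catalysed desymmetrising oxa-Michael addition of the hydroxyl group (the matched enantiomer of TRIP, toluene) then closes the ring with retention at the carbinol and gives 7. The arm that puts the C3 methyl next to the flat enone carbon and not next to the allyl group is also the one expected from the substrate alone.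

**Step 2.** The O-allyl ether may be the resting state, and the ketone α-carbon may be allylated once the phenol is consumed. The fallback sets out from 3 and comes back at 4, and it reverses the polarity. Phenol 3 is oxidised with PhI(OAc)2 in MeOH at 0 °C to the masked ortho-benzoquinone rac-4-[1-(3,4-dimethoxyphenyl)-1-oxopropan-2-yl]-2,6,6-trimethoxycyclohexa-2,4-dien-1-one F3. Its ketal is ionised with BF3·OEt2 in CH2Cl2 at −78 °C and the cation is trapped by allyltrimethylsilane (Hosomi–Sakurai-type allylation of a quinone monoketal cation). Attack at the alkyl-bearing carbon gives 4 directly; an adduct at a methoxy-bearing carbon converges on 4 by Cope rearrangement on warming.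

**Step 1.** The aryl bromide is very electron-rich once its phenol is deprotonated, and may add slowly to palladium. The fallback sets out from 2 and comes back at 3. Phenol 2 is protected (MOMCl, i-Pr2NEt, CH2Cl2) as 5-bromo-1,3-dimethoxy-2-(methoxymethoxy)benzene F1. This neutral aryl bromide is coupled with 1 under the step 1 conditions (NaOt-Bu 1.3 equiv) to give rac-1-(3,4-dimethoxyphenyl)-2-[3,5-dimethoxy-4-(methoxymethoxy)phenyl]propan-1-one F2. The acetal is removed with HCl in MeOH at 40 °C to give 3.

## Further compounds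

F1 | step 1 | 5-bromo-1,3-dimethoxy-2-(methoxymethoxy)benzene | COCOc1c(OC)cc(Br)cc1OC
F2 | step 1 | rac-1-(3,4-dimethoxyphenyl)-2-[3,5-dimethoxy-4-(methoxymethoxy)phenyl]propan-1-one | CC(C(=O)c1ccc(OC)c(OC)c1)c1cc(OC)c(OCOC)c(OC)c1
F3 | step 2 | rac-4-[1-(3,4-dimethoxyphenyl)-1-oxopropan-2-yl]-2,6,6-trimethoxycyclohexa-2,4-dien-1-one | CC(C(=O)c1ccc(OC)c(OC)c1)C1=CC(OC)(OC)C(=O)C(OC)=C1
F4 | step 3 | (1R,2R)-1-(3,4-dimethoxyphenyl)-2-(4-hydroxy-3,5-dimethoxyphenyl)propan-1-ol | O[C@@H](c1ccc(OC)c(OC)c1)[C@H](C)c1cc(OC)c(O)c(OC)c1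
F5 | step 3 | (1S,2R)-1-(3,4-dimethoxyphenyl)-2-(4-hydroxy-3,5-dimethoxyphenyl)propyl 4-nitrobenzoate | O=C(O[C@H](c1ccc(OC)c(OC)c1)[C@H](C)c1cc(OC)c(O)c(OC)c1)c1ccc([N+](=O)[O-])cc1
F6 | step 3 | (1S,2R)-1-(3,4-dimethoxyphenyl)-2-(4-hydroxy-3,5-dimethoxyphenyl)propan-1-ol | O[C@H](c1ccc(OC)c(OC)c1)[C@H](C)c1cc(OC)c(O)c(OC)c1
F7 | step 3 | 4-[(1S,2R)-1-(3,4-dimethoxyphenyl)-1-hydroxypropan-2-yl]-2,6-dimethoxy-4-(prop-2-en-1-yl)cyclohexa-2,5-dien-1-one | O[C@H](c1ccc(OC)c(OC)c1)[C@H](C)C1(CC=C)C=C(OC)C(=O)C(OC)=C1
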